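# Total synthesis of (+)-(7S,8R,8'R)-5,5'-dimethoxylariciresinol

**Retrosynthesis**
1. The target comes from global O-debenzylation of the 2,3,4-trisubstituted THF (19). C9 is carried as a tBu ester until the end.
2. The THF ring is formed last, by 5-exo-tet Williamson closure of the C7 alkoxide onto a C9' tosylate. The C7–O bond is never broken, so C7 keeps its configuration.
3. The C7/C8 stereocenters (syn-β-hydroxy ester) come from a ketoreductase dynamic kinetic resolution of an α-aroyl succinate. The Me and tBu esters are told apart by LiBH4 chemoselectivity.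
4. That ketoester comes from Claisen (Weinreb) aroylation of a differentiated (R)-2-arylmethylsuccinate. C8' is set first by Ru-BINAP asymmetric hydrogenation of a Stobbe half-ester made from syringaldehyde benzyl ether and dimethyl succinate.

Assumptions (one line each):
- The phenols are carried as benzyl ethers.
- The BINAP enantiomer and the KRED are matched to the stated configurations by a small screen.

---

## Route

**Step 1**
Reactants: 1 syringaldehyde; 2 benzyl bromide
Product: 3 4-(benzyloxy)-3,5-dimethoxybenzaldehyde
Conditions: BnBr, K2CO3, DMF, 60 °C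
Reagents that add atoms: benzyl bromide, BrCc1ccccc1
Why: Williamson O-benzylation masks the acidic phenol so it survives the Stobbe, LDA and hydride steps, and it is removed at the end by hydrogenolysis.

**Step 2**
Reactants: 3
Product: 4 4-(benzyloxy)-3,5-dimethoxybenzoic acid
Conditions: NaClO2, NaH2PO4, 2-methylbut-2-ene, t-BuOH/H2O, rt
Reagents that add atoms: sodium chlorite (oxygen source), [Na+].[O-][Cl]=O
Why: Pinnick oxidation converts the aldehyde chemoselectively to the acid, and the alkene scavenges HOCl so the electron-rich ring is not chlorinated.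

**Step 3**
Reactants: 4; 5 N,O-dimethylhydroxylamine hydrochloride
Product: 6 4-(benzyloxy)-N,3,5-trimethoxy-N-methylbenzamide (Weinreb amide)
Conditions: CDI, CH2Cl2, rt; then 5, Et3N, rt
Reagents that add atoms: N,O-dimethylhydroxylamine hydrochloride, CONC.Cl
Why: CDI activation and amidation give a Weinreb amide, whose stable chelated tetrahedral intermediate allows clean single acylation of an ester enolate in Step 7.

**Step 4**
Reactants: 3; 7 dimethyl succinate
Product: 8 (E)-4-aryl-3-(methoxycarbonyl)but-3-enoic acid (Stobbe half-ester)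
Conditions: t-BuOK, t-BuOH, reflux; then aq. HCl
Reagents that add atoms: dimethyl succinate, COC(=O)CCC(=O)OC
Why: Stobbe condensation proceeds through the γ-lactone and E1cB ring-opening, giving the E-alkylidene succinate with the free acid on the CH2 side and the ester on the alkylidene carbon.

**Step 5**
Reactants: 8
Product: 9 (R)-3-(arylmethyl)-4-methoxy-4-oxobutanoic acid
Conditions: H2 (50 bar), Ru(OAc)2[(S)-BINAP] (0.5 mol%), MeOH, 50 °C
Reagents that add atoms: none (H2 adds only H)
Why: Carboxylate-directed Ru-BINAP asymmetric hydrogenation of the trisubstituted alkene sets the first stereocenter (C8', R) by catalyst control; the benzyl ether is untouched under homogeneous conditions.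

**Step 6**
Reactants: 9; 10 di-tert-butyl dicarbonate; 11 tert-butanol
Product: 12 4-tert-butyl 1-methyl (R)-2-(arylmethyl)succinate
Conditions: Boc2O, DMAP (cat.), t-BuOH, rt
Reagents that add atoms: tert-butanol, CC(C)(C)O (Boc2O, CC(C)(C)OC(=O)OC(=O)OC(C)(C)C, only activates the acid and leaves no atoms)
Why: Takeda-type Boc2O/DMAP esterification converts the acid selectively to the tBu ester, so the two esters become chemically distinguishable; C8' is not touched.

**Step 7**
Reactants: 12; 6
Product: 13 α-aroyl succinate (β-keto tBu ester; C8 is an epimerizing mixture, C8' = R)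
Conditions: LDA (1.05 equiv), THF, −78 °C; then 6, −78 → 0 °C; NH4Cl
Reagents that add atoms: Weinreb amide 6 (supplies the aroyl group), CON(C)C(=O)c1cc(OC)c(OCc2ccccc2)c(OC)c1
Why: Kinetic LDA deprotonation occurs at the unhindered CH2 α to the tBu ester rather than at the tertiary C8'–H, and Weinreb acylation gives the β-keto ester without over-addition; C8' is not epimerized at −78 °C.

**Step 8**
Reactants: 13
Product: 14 4-tert-butyl 1-methyl (2R,3S)-2-(arylmethyl)-3-[(S)-aryl(hydroxy)methyl]succinate (7S,8S-syn)
Conditions: KRED (ketoreductase from a commercial panel, syn-(S,S)-selective), NADP+ (cat.), i-PrOH (20% v/v), KPi buffer pH 7.5, DMSO (10% v/v), 30 °C, 48 h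
Reagents that add atoms: none (hydride from NADPH, proton from medium)
Why: The acidic C8–H epimerizes in the buffer, and the ketoreductase reduces one diastereotopic face of the ketone in one epimer faster, so a dynamic kinetic resolution sets C7 (S) and C8 (S in this intermediate, R in the target) together, matched to C8' so that the 8,8'-cis relationship results.

**Step 9**
Reactants: 14
Product: 15 tert-butyl (2S,3R)-4-hydroxy-3-(arylmethyl)-2-[(S)-aryl(hydroxy)methyl]butanoate
Conditions: LiBH4 (3 equiv), THF, 0 → 45 °C
Reagents that add atoms: none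
Why: LiBH4 reduces the unhindered methyl ester (helped by the neighbouring alkoxyborohydride) but not the hindered tBu ester, and any γ-lactone formed from 14 on standing is reduced to the same diol; no stereocenter is affected.

**Step 10**
Reactants: 15; 16 p-toluenesulfonyl chloride
Product: 17 primary tosylate of 15
Conditions: TsCl (1.1 equiv), Et3N, Me3N·HCl (cat.), CH2Cl2, 0 °C
Reagents that add atoms: p-toluenesulfonyl chloride, Cc1ccc(S(=O)(=O)Cl)cc1
Why: Amine-catalysed sulfonylation is selective for the unhindered primary alcohol over the hindered secondary benzylic alcohol, so this is an O-sulfonylation with no stereochemical change.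

**Step 11**
Reactants: 17
Product: 18 tert-butyl (2S,3S,4R)-2-aryl-4-(arylmethyl)tetrahydrofuran-3-carboxylate
Conditions: NaH (1.1 equiv), THF, 0 °C → rt
Reagents that add atoms: none (TsO⁻ is lost)
Why: Intramolecular Williamson etherification (5-exo-tet) of the C7 alkoxide onto the C9' tosylate forms the THF ring with retention at C7, giving the 7,8-trans, 8,8'-cis arrangement.

**Step 12**
Reactants: 18
Product: 19 [(2S,3R,4R)-2-aryl-4-(arylmethyl)tetrahydrofuran-3-yl]methanol (bis-O-benzyl)
Conditions: LiAlH4 (2 equiv), THF, 0 °C → rt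
Reagents that add atoms: none
Why: Hydride reduction of the tBu ester gives the C9 primary alcohol; the cyclic ether and benzyl ethers are inert and the stereocenters are not involved.

**Step 13**
Reactants: 19
Product: 20 (+)-(7S,8R,8'R)-5,5'-dimethoxylariciresinol
Conditions: H2 (1 atm), 10% Pd/C, EtOAc/MeOH (1:1), rt
Reagents that add atoms: none (toluene is lost)
Why: Catalytic hydrogenolysis cleaves both aryl benzyl ethers under mild conditions, while the THF C–O bonds and all stereocenters are retained.

---

## Compound list

| # | Name | SMILES | Role |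
|---|---|---|---|
| 1 | syringaldehyde | COc1cc(C=O)cc(OC)c1O | starting material |
| 2 | benzyl bromide | BrCc1ccccc1 | starting material |
| 3 | 4-(benzyloxy)-3,5-dimethoxybenzaldehyde | COc1cc(C=O)cc(OC)c1OCc1ccccc1 | intermediate |
| 4 | 4-(benzyloxy)-3,5-dimethoxybenzoic acid | COc1cc(C(=O)O)cc(OC)c1OCc1ccccc1 | intermediate |
| 5 | N,O-dimethylhydroxylamine hydrochloride | CONC.Cl | starting material |
| 6 | Weinreb amide of 4 | CON(C)C(=O)c1cc(OC)c(OCc2ccccc2)c(OC)c1 | intermediate |
| 7 | dimethyl succinate | COC(=O)CCC(=O)OC | starting material |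
| 8 | (E)-Stobbe half-ester | COC(=O)/C(CC(=O)O)=C/c1cc(OC)c(OCc2ccccc2)c(OC)c1 | intermediate |
| 9 | (R)-3-(arylmethyl)-4-methoxy-4-oxobutanoic acid | COC(=O)[C@H](Cc1cc(OC)c(OCc2ccccc2)c(OC)c1)CC(=O)O | intermediate |
| 10 | di-tert-butyl dicarbonate | CC(C)(C)OC(=O)OC(=O)OC(C)(C)C | starting material (reagent) |
| 11 | tert-butanol | CC(C)(C)O | starting material (reagent) |
| 12 | 4-tert-butyl 1-methyl (R)-2-(arylmethyl)succinate | COC(=O)[C@H](Cc1cc(OC)c(OCc2ccccc2)c(OC)c1)CC(=O)OC(C)(C)C | intermediate |
| 13 | α-aroyl succinate (C8 epimerizing) | COC(=O)[C@H](Cc1cc(OC)c(OCc2ccccc2)c(OC)c1)C(C(=O)OC(C)(C)C)C(=O)c1cc(OC)c(OCc2ccccc2)c(OC)c1 | intermediate |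
| 14 | (2R,3S,7S)-syn-β-hydroxy diester | COC(=O)[C@H](Cc1cc(OC)c(OCc2ccccc2)c(OC)c1)[C@@H]([C@H](O)c1cc(OC)c(OCc2ccccc2)c(OC)c1)C(=O)OC(C)(C)C | intermediate |
| 15 | diol tBu ester | OC[C@H](Cc1cc(OC)c(OCc2ccccc2)c(OC)c1)[C@@H]([C@H](O)c1cc(OC)c(OCc2ccccc2)c(OC)c1)C(=O)OC(C)(C)C | intermediate |
| 16 | p-toluenesulfonyl chloride | Cc1ccc(S(=O)(=O)Cl)cc1 | starting material (reagent) |
| 17 | primary tosylate | Cc1ccc(S(=O)(=O)OC[C@H](Cc2cc(OC)c(OCc3ccccc3)c(OC)c2)[C@@H]([C@H](O)c2cc(OC)c(OCc3ccccc3)c(OC)c2)C(=O)OC(C)(C)C)cc1 | intermediate |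
| 18 | THF tBu ester | COc1cc(C[C@H]2CO[C@H](c3cc(OC)c(OCc4ccccc4)c(OC)c3)[C@H]2C(=O)OC(C)(C)C)cc(OC)c1OCc1ccccc1 | intermediate |
| 19 | bis-O-benzyl lariciresinol analogue | COc1cc(C[C@H]2CO[C@H](c3cc(OC)c(OCc4ccccc4)c(OC)c3)[C@H]2CO)cc(OC)c1OCc1ccccc1 | intermediate |
| 20 | (+)-(7S,8R,8'R)-5,5'-dimethoxylariciresinol | COc1cc(C[C@H]2CO[C@H](c3cc(OC)c(O)c(OC)c3)[C@H]2CO)cc(OC)c1O | target |

---

**Total steps:** 13 (including the two-step Weinreb-amide branch, 2 → 3).
**Longest linear sequence:** 11 steps (1 → 4 → 5 → 6 → 7 → 8 → 9 → 10 → 11 → 12 → 13, starting from syringaldehyde).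

**Three steps most likely to fail**
1. **Step 8 (KRED dynamic kinetic resolution):** the α-branched, bulky β-ketoester may be poorly accepted, or the enzyme may give the wrong C8 epimer relative to C8' (8,8'-trans).
   - Fallback: replace the enzyme with a chemocatalytic Noyori–Ikariya Ru-TsDPEN asymmetric transfer hydrogenation DKR (HCO2H/Et3N) of 13 to give the syn alcohol 14.
2. **Step 7 (Claisen aroylation):** this step risks poor enolate regioselectivity, partial C8' deprotonation, and low reactivity of the hindered enolate toward the electron-rich Weinreb amide.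
   - Fallback: convert 12 to (R)-β-(arylmethyl)-γ-butyrolactone (LiBH4, then TFA). Do a trans-selective aldol with aldehyde 3, reduce with LiAlH4 to the triol, and close the ring by acid-catalysed benzylic (SN1) cyclodehydration. The 7-epimers are then separated chromatographically.
3. **Step 11 (NaH Williamson cyclization):** the β-alkoxy ester may undergo retro-aldol, C8 epimerization or elimination of the tosylate.
   - Fallback: lactonize 14 (cat. acid) to the γ-aryl lactone. Reduce it with DIBAL to the lactol, then apply Et3SiH/TMSOTf oxocarbenium reduction to give the THF 18 without any alkoxide intermediate.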